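**Retrosynthetic overview**
- Last operation: two C–O disconnections at once, the pyranone O1–C2 bond and the 7-O–prenyl bond. These lead back to a 2,4-dihydroxy-3-methoxydeoxybenzoin and one amide acetal that carries both the one-carbon unit (C2) and the prenyl groups.
- The amide acetal comes from DMF dimethyl acetal and prenyl alcohol by alkoxy exchange.
- The deoxybenzoin comes from 2-methoxyresorcinol and 4-methoxyphenylacetic acid by Friedel–Crafts acylation (C4–C4a bond).
- Ring order: rings A and B are bought as the two arenes; ring C (the pyranone) is closed last, in the same flask in which the prenyl ether is formed.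

Assumption: the target has no stereocentre and no stereogenic double bond (the prenyl alkene carries two identical methyl groups), so it is one achiral compound and no enantiocontrol is needed.

**Step 1**
Reactants: 1 2-methoxybenzene-1,3-diol (2-methoxyresorcinol); 2 2-(4-methoxyphenyl)acetic acid
Product: 3 1-(2,4-dihydroxy-3-methoxyphenyl)-2-(4-methoxyphenyl)ethan-1-one
Conditions: neat BF3·OEt2 as solvent, 85 °C, 2 h, N2; then aq NaOAc, recrystallise (EtOH/H2O)
Reagents that add atoms: none
Why: Friedel–Crafts (Nencki-type) acylation in which BF3 activates the acid and the symmetric resorcinol reacts at C4 (= C6), ortho to one OH and para to the other, so only one regioisomer can form, the product being protected from a second acylation as its boron chelate; water is the only co-product and no stereocentre is formed.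

**Step 2**
Reactants: 4 N,N-dimethylformamide dimethyl acetal (1,1-dimethoxy-N,N-dimethylmethanamine); 5 3-methylbut-2-en-1-ol (prenyl alcohol)
Product: 6 N,N-dimethylformamide bis(3-methylbut-2-en-1-yl) acetal (N,N-dimethyl-1,1-bis[(3-methylbut-2-en-1-yl)oxy]methanamine)
Conditions: 5 (3 equiv), cyclohexane, 80 °C, distil off the MeOH azeotrope until no OMe signal remains (1H NMR); strip excess 5 in vacuum; bulb-to-bulb distil (bath ≤ 90 °C, 0.1 mbar)
Reagents that add atoms: none
Why: Amide-acetal alkoxy exchange (transacetalisation), in which the acetal ionises reversibly to an alkoxymethyleneiminium alkoxide pair that swaps alkoxy groups with the free alcohol, driven to completion by removing the low-boiling methanol and kept well below the temperature at which allyl amide acetals rearrange; no stereocentre.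

**Step 3**
Reactants: 3 1-(2,4-dihydroxy-3-methoxyphenyl)-2-(4-methoxyphenyl)ethan-1-one; 6 N,N-dimethylformamide bis(3-methylbut-2-en-1-yl) acetal
Product: 9 8-methoxy-3-(4-methoxyphenyl)-7-[(3-methylbut-2-en-1-yl)oxy]-4H-chromen-4-one (the target), via enaminoketone 7 (not isolated), via hydroxyisoflavone 8 (not isolated)
Conditions: 6 (2.6 equiv), toluene (0.25 M), 70 °C, 2 h, then 100 °C, 8 h, slow N2 sweep; then 5% aq citric acid, rt, 20 min; crystallise (MeOH) or chromatograph
Reagents that add atoms: none
Why: Proposed new method: an annulative O-prenylation in which one purpose-built amide acetal acts twice, first as the formyl-level C1 donor (its iminium carbon is attacked by the enol of the benzylic ketone to give enaminoketone 7, whose chelated 2-OH then adds to the enamine carbon and expels HNMe2, closing ring C through the O1–C2 bond to give 8) and then as the prenyl donor (the acidic 7-OH of 8 protonates a second acetal to the ion pair [Me2N=CH–O-prenyl]+ ArO−, which collapses by SN2 attack of the phenoxide on the unhindered primary allylic CH2 with loss of DMF, forming the aryl prenyl ether); an early prenyl transfer to the 4-OH of 3 leads to the same product, the less acidic, hydrogen-bonded 2-OH is spared because ring closure is intramolecular, and the neutral conditions at ≤ 100 °C are far below the Claisen threshold of aryl prenyl ethers; the closest known reaction types are the DMF dimethyl acetal annulation of 2-hydroxydeoxybenzoins to isoflavones and the O-alkylation of phenols and carboxylic acids by DMF dialkyl acetals (the 7-O-methylation seen as a side reaction of DMF dimethyl acetal on free 7-hydroxy substrates is the same pathway), but a prenyl-bearing amide acetal used for ring closure and prenyl ether formation in one operation has not been described; no stereocentre is formed.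

**Compound list**
1 | 2-methoxybenzene-1,3-diol (2-methoxyresorcinol) | COc1c(O)cccc1O | starting material
2 | 2-(4-methoxyphenyl)acetic acid | COc1ccc(CC(=O)O)cc1 | starting material
3 | 1-(2,4-dihydroxy-3-methoxyphenyl)-2-(4-methoxyphenyl)ethan-1-one | COc1ccc(CC(=O)c2ccc(O)c(OC)c2O)cc1 | intermediate
4 | N,N-dimethylformamide dimethyl acetal | COC(OC)N(C)C | starting material
5 | 3-methylbut-2-en-1-ol (prenyl alcohol) | CC(C)=CCO | starting material
6 | N,N-dimethylformamide bis(3-methylbut-2-en-1-yl) acetal | CN(C)C(OCC=C(C)C)OCC=C(C)C | intermediate
7 | (E)-3-(dimethylamino)-1-(2,4-dihydroxy-3-methoxyphenyl)-2-(4-methoxyphenyl)prop-2-en-1-one (enaminoketone, formed in the flask; C=C geometry labile, drawn E) | CN(C)/C=C(\c1ccc(OC)cc1)C(=O)c1ccc(O)c(OC)c1O | intermediate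
8 | 7-hydroxy-8-methoxy-3-(4-methoxyphenyl)-4H-chromen-4-one (hydroxyisoflavone, formed in the flask) | COc1ccc(-c2coc3c(OC)c(O)ccc3c2=O)cc1 | intermediate
9 | 8-methoxy-3-(4-methoxyphenyl)-7-[(3-methylbut-2-en-1-yl)oxy]-4H-chromen-4-one | COc1ccc(-c2coc3c(OC)c(OCC=C(C)C)ccc3c2=O)cc1 | target

**Step count and risks**
Total step count: 3. Longest linear sequence: 2 (1 + 2 → 3 → 9; the reagent branch 4 + 5 → 6 is a single step).

Most likely to fail: step 3, the proposed new step.
- Risks: the prenyl transfer may be incomplete and leave 8. The 2-OH may be prenylated before ring closure. Liberated dimethylamine may consume reagent. Some attack may occur at the tertiary allyl terminus.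
- Fallback (known chemistry): it sets out from 3. Treatment with prenyl bromide (1.05 equiv) and K2CO3 (1.1 equiv) in refluxing acetone alkylates only the non-chelated 4-OH and gives 1-[2-hydroxy-3-methoxy-4-[(3-methylbut-2-en-1-yl)oxy]phenyl]-2-(4-methoxyphenyl)ethan-1-one F1. Heating F1 with the commercial acetal 4 (3 equiv) in toluene at 90 °C, followed by a dilute acid wash, closes ring C by the standard enaminone condensation–cyclisation and comes back to the route at 9.
- This fallback separates ether formation (Williamson, done first) from ring closure (done last with an acetal that has no prenyl to transfer). It makes step 2 unnecessary, so the total stays at three steps.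

Second: step 2.
- Risks: exchange may stop short, leaving O-methyl groups that would later transfer methyl to the 7-OH. The acetal may be lost to hydrolysis or heat during distillation.
- Fallback: it sets out from 5. Heating 5 (2.2 equiv) with tris(dimethylamino)methane, HC(NMe2)3, in toluene at 60 °C under an N2 sweep replaces amino groups stepwise. This first gives N,N,N',N'-tetramethyl-1-[(3-methylbut-2-en-1-yl)oxy]methanediamine F2, which is not isolated, and then 6, where it rejoins the route.
- Volatile dimethylamine is the driving force, and no O-methyl group is ever present.

Third: step 1.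
- Risks: modest yield from O-acylation, or partial loss of the flanked 3-OMe in hot BF3·OEt2.
- Fallback: it sets out from 1 and uses a Houben–Hoesch reaction instead of the acid. Commercial 2-(4-methoxyphenyl)acetonitrile, ZnCl2 and dry HCl in Et2O at 0 °C precipitate 1-(2,4-dihydroxy-3-methoxyphenyl)-2-(4-methoxyphenyl)ethan-1-iminium chloride F3. Hydrolysis in water at 90 °C returns to the route at 3.

**Further compounds**
F1 | step 3 | 1-[2-hydroxy-3-methoxy-4-[(3-methylbut-2-en-1-yl)oxy]phenyl]-2-(4-methoxyphenyl)ethan-1-one | COc1ccc(CC(=O)c2ccc(OCC=C(C)C)c(OC)c2O)cc1
F2 | step 2 | N,N,N',N'-tetramethyl-1-[(3-methylbut-2-en-1-yl)oxy]methanediamine | CN(C)C(OCC=C(C)C)N(C)C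
F3 | step 1 | 1-(2,4-dihydroxy-3-methoxyphenyl)-2-(4-methoxyphenyl)ethan-1-iminium chloride | COc1ccc(CC(=[NH2+])c2ccc(O)c(OC)c2O)cc1.[Cl-]
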